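## Retrosynthetic overview

1. Ring A is the cyclopentanone (C1 quaternary carbon, C2 ketone, C3 carbinol, C4, C5); ring B is the 14-membered dilactone bridging C1/C3; ring C is the 14-membered keto-dilactone fused at C4–C5. Target ⇒ (desilylation, deallylation) ⇒ Michael disconnection C1–CH(CO2H): ring-A β-keto ester 30 + acyclic enedione 28.
2. 30 ⇒ new catalytic formal [3+2] Michael/aldol annulation (C1–C5 and C3–C4 bonds, ring A) of dione macrolide 18 with enedione macrolide 21.
3. 18 and 21 ⇒ one macrocycle 16 (dihydroxylation/oxidation, or epoxidation/E1cB/oxidation) ⇒ ring-closing metathesis of diene 15.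
4. 15 (Lindlar semi-hydrogenation, Z) and 28 (trans-hydroalumination, E; cross-metathesis) ⇒ one propargylic alcohol 10 ⇒ asymmetric alkynylation of (S)-lactaldehyde 8 with the propiolate 5 of (S)-hex-5-en-2-ol.
5. Ring order: the two 14-membered rings first (as 16, then 18 and 21), ring A last; closing ring A turns the two macrolides into ring B (bridged) and ring C (fused).

Assumption: the SMILES is taken literally (both ring enoates Z, side-chain enoate E); centres that are oxidised away later (in 17, 19, 20, 26, 27) and the metathesis olefin geometry (16, 24, 25) are carried as mixtures with one isomer drawn; TES = triethylsilyl, TBS = tert-butyldimethylsilyl.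

## Route

Step 1
Reactants: 1 (S)-propylene oxide; 2 allylmagnesium bromide
Product: 3 (S)-hex-5-en-2-ol
Conditions: CuI (10 mol %), THF, −40 → 0 °C; aq. NH4Cl
Reagents that add atoms: none
Why: Copper-catalysed Grignard opening of the epoxide (SN2 at the unhindered CH2) leaves the C–O stereocentre untouched, so 3 is (S).

Step 2
Reactants: 3 (S)-hex-5-en-2-ol; 4 propiolic acid
Product: 5 (S)-hex-5-en-2-yl prop-2-ynoate
Conditions: DCC, DMAP (5 mol %), CH2Cl2, −20 → 0 °C
Reagents that add atoms: none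
Why: Steglich esterification at low temperature; the carbinol centre is not involved.

Step 3
Reactants: 6 ethyl (S)-lactate
Product: 7 ethyl (S)-2-(triethylsilyloxy)propanoate
Conditions: TESCl, imidazole, CH2Cl2, 0 °C → rt
Reagents that add atoms: chlorotriethylsilane (TESCl), CC[Si](Cl)(CC)CC
Why: Silyl ether formation on oxygen; the stereocentre is untouched.

Step 4
Reactants: 7 ethyl (S)-2-(triethylsilyloxy)propanoate
Product: 8 (S)-2-(triethylsilyloxy)propanal
Conditions: i-Bu2AlH (1.05 equiv), CH2Cl2, −78 °C; aq. potassium sodium tartrate (KNaC4H4O6); used at once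
Reagents that add atoms: none
Why: Low-temperature half-reduction of the ester through the stable aluminium hemiacetal; immediate use avoids epimerisation of the α-silyloxy aldehyde.

Step 5
Reactants: 8 (S)-2-(triethylsilyloxy)propanal; 5 (S)-hex-5-en-2-yl prop-2-ynoate
Product: 10 (S)-hex-5-en-2-yl (4R,5S)-4-hydroxy-5-(triethylsilyloxy)hex-2-ynoate, via methylzinc alkynylide 9 (not isolated)
Conditions: 5 (2.8 equiv), ZnMe2 (2.9 equiv), (R,R)-ProPhenol (10 mol %), Ph3PO (20 mol %), toluene, 0 °C, 1 h; then 8, 4 °C, 48 h; aq. NH4Cl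
Reagents that add atoms: none
Why: Zinc–ProPhenol asymmetric alkynylation: the alkynylide 9 adds to the Re face of the aldehyde, which sets C4 (R) anti to C5; the (R,R)-ligand is taken as the antipode that delivers to this face, and it reinforces the Felkin–Anh preference of the α-silyloxy aldehyde.

Step 6
Reactants: 10 (S)-hex-5-en-2-yl (4R,5S)-4-hydroxy-5-(triethylsilyloxy)hex-2-ynoate
Product: 11 (S)-hex-5-en-2-yl (4R,5S)-4-(tert-butyldimethylsilyloxy)-5-(triethylsilyloxy)hex-2-ynoate
Conditions: TBSOTf, 2,6-lutidine, CH2Cl2, −78 °C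
Reagents that add atoms: tert-butyldimethylsilyl triflate (TBSOTf), CC(C)(C)[Si](C)(C)OS(=O)(=O)C(F)(F)F
Why: Silylation of the propargylic alcohol with the silyl triflate; no stereocentre is touched.

Step 7
Reactants: 11 (S)-hex-5-en-2-yl (4R,5S)-4-(tert-butyldimethylsilyloxy)-5-(triethylsilyloxy)hex-2-ynoate
Product: 12 (S)-hex-5-en-2-yl (4R,5S)-4-(tert-butyldimethylsilyloxy)-5-hydroxyhex-2-ynoate
Conditions: PPTS (0.2 equiv), MeOH/CH2Cl2 1:1, 0 °C
Reagents that add atoms: none
Why: Acid-catalysed methanolysis cleaves the secondary TES ether much faster than the TBS ether, and the linear ynoate cannot lactonise onto the freed 5-OH.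

Step 8
Reactants: 12 (S)-hex-5-en-2-yl (4R,5S)-4-(tert-butyldimethylsilyloxy)-5-hydroxyhex-2-ynoate; 13 but-3-enoic acid
Product: 14 (S)-hex-5-en-2-yl (4R,5S)-5-(but-3-enoyloxy)-4-(tert-butyldimethylsilyloxy)hex-2-ynoate
Conditions: DCC, DMAP (10 mol %), CH2Cl2, 0 °C
Reagents that add atoms: none
Why: Steglich esterification kept cold with little DMAP so that the β,γ-olefin does not move into conjugation.

Step 9
Reactants: 14 (S)-hex-5-en-2-yl (4R,5S)-5-(but-3-enoyloxy)-4-(tert-butyldimethylsilyloxy)hex-2-ynoate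
Product: 15 (S)-hex-5-en-2-yl (2Z,4R,5S)-5-(but-3-enoyloxy)-4-(tert-butyldimethylsilyloxy)hex-2-enoate
Conditions: H2 (1 atm), Pd/CaCO3 poisoned with Pb(OAc)2, quinoline, EtOAc, rt, stopped at 1.0 equiv H2
Reagents that add atoms: none
Why: Lindlar semi-hydrogenation (syn addition of H2) gives the (Z)-enoate; quinoline and uptake control spare the terminal olefins, and both neighbouring oxygens are capped so the (Z)-enoate cannot lactonise.

Step 10
Reactants: 15 (S)-hex-5-en-2-yl (2Z,4R,5S)-5-(but-3-enoyloxy)-4-(tert-butyldimethylsilyloxy)hex-2-enoate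
Product: 16 (3Z,5R,6S,10E,14S)-5-(tert-butyldimethylsilyloxy)-6,14-dimethyl-1,7-dioxacyclotetradeca-3,10-diene-2,8-dione
Conditions: second-generation Grubbs catalyst RuCl2(=CHPh)(PCy3)(H2IMes) (10 mol %), 1,4-benzoquinone (20 mol %), CH2Cl2 (1 mM), 40 °C
Reagents that add atoms: none
Why: Ring-closing metathesis of the two terminal olefins (the hindered, electron-poor (Z)-enoate is inert) closes the 14-membered ring; the geometry of the new olefin is irrelevant because it is oxidised next.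

Step 11
Reactants: 16 (3Z,5R,6S,10E,14S)-5-(tert-butyldimethylsilyloxy)-6,14-dimethyl-1,7-dioxacyclotetradeca-3,10-diene-2,8-dione
Product: 17 (3Z,5R,6S,14S)-5-(tert-butyldimethylsilyloxy)-10,11-dihydroxy-6,14-dimethyl-1,7-dioxacyclotetradec-3-ene-2,8-dione
Conditions: OsO4 (2 mol %), NMO (1.2 equiv), acetone/H2O 10:1, 0 °C; crude diol used at once
Reagents that add atoms: N-methylmorpholine N-oxide (NMO), C[N+]1([O-])CCOCC1; water, O
Why: Upjohn dihydroxylation takes the isolated, more electron-rich olefin in preference to the silyloxy-shielded enoate; the two new carbinol centres are destroyed in the next step.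

Step 12
Reactants: 17 (3Z,5R,6S,14S)-5-(tert-butyldimethylsilyloxy)-10,11-dihydroxy-6,14-dimethyl-1,7-dioxacyclotetradec-3-ene-2,8-dione
Product: 18 (3Z,5R,6S,14S)-5-(tert-butyldimethylsilyloxy)-6,14-dimethyl-1,7-dioxacyclotetradec-3-ene-2,8,10,11-tetrone
Conditions: IBX (4 equiv), DMSO, rt; used directly
Reagents that add atoms: none
Why: IBX oxidises both secondary alcohols to the vicinal dione without glycol cleavage, giving the β,γ-diketo ester (largely enolised).

Step 13
Reactants: 16 (3Z,5R,6S,10E,14S)-5-(tert-butyldimethylsilyloxy)-6,14-dimethyl-1,7-dioxacyclotetradeca-3,10-diene-2,8-dione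
Product: 19 (3Z,5R,6S,14S)-5-(tert-butyldimethylsilyloxy)-10,11-epoxy-6,14-dimethyl-1,7-dioxacyclotetradec-3-ene-2,8-dione
Conditions: mCPBA (1.2 equiv), NaHCO3, CH2Cl2, 0 °C
Reagents that add atoms: 3-chloroperbenzoic acid (mCPBA), OOC(=O)c1cccc(Cl)c1
Why: Prilezhaev epoxidation; the electrophilic peracid selects the isolated olefin over the electron-poor enoate.

Step 14
Reactants: 19 (3Z,5R,6S,14S)-5-(tert-butyldimethylsilyloxy)-10,11-epoxy-6,14-dimethyl-1,7-dioxacyclotetradec-3-ene-2,8-dione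
Product: 20 (3Z,5R,6S,9E,14S)-5-(tert-butyldimethylsilyloxy)-11-hydroxy-6,14-dimethyl-1,7-dioxacyclotetradeca-3,9-diene-2,8-dione
Conditions: DBU (1.1 equiv), CH2Cl2, 0 °C
Reagents that add atoms: none
Why: E1cB opening of the β,γ-epoxy ester by deprotonation at C9 gives the (E)-γ-hydroxy enoate, which cannot lactonise.

Step 15
Reactants: 20 (3Z,5R,6S,9E,14S)-5-(tert-butyldimethylsilyloxy)-11-hydroxy-6,14-dimethyl-1,7-dioxacyclotetradeca-3,9-diene-2,8-dione
Product: 21 (3Z,5R,6S,9E,14S)-5-(tert-butyldimethylsilyloxy)-6,14-dimethyl-1,7-dioxacyclotetradeca-3,9-diene-2,8,11-trione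
Conditions: Dess–Martin periodinane (1.5 equiv), NaHCO3, CH2Cl2, 0 °C → rt
Reagents that add atoms: none
Why: Dess–Martin oxidation of the allylic alcohol gives the (E)-4-oxo-2-enoate.

Step 16
Reactants: 10 (S)-hex-5-en-2-yl (4R,5S)-4-hydroxy-5-(triethylsilyloxy)hex-2-ynoate
Product: 22 (S)-hex-5-en-2-yl (2E,4R,5S)-4-hydroxy-5-(triethylsilyloxy)hex-2-enoate
Conditions: NaAlH2(OCH2CH2OMe)2 (2 equiv), THF, −72 °C; aq. potassium sodium tartrate (KNaC4H4O6)
Reagents that add atoms: none
Why: Hydroxyl-directed trans-hydroalumination of the γ-hydroxy ynoate followed by protonolysis gives the (E)-enoate without touching the ester or the carbinol centres.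

Step 17
Reactants: 22 (S)-hex-5-en-2-yl (2E,4R,5S)-4-hydroxy-5-(triethylsilyloxy)hex-2-enoate
Product: 23 (S)-hex-5-en-2-yl (2E,4R,5S)-4-(tert-butyldimethylsilyloxy)-5-(triethylsilyloxy)hex-2-enoate
Conditions: TBSOTf, 2,6-lutidine, CH2Cl2, −78 °C
Reagents that add atoms: tert-butyldimethylsilyl triflate (TBSOTf), CC(C)(C)[Si](C)(C)OS(=O)(=O)C(F)(F)F
Why: Silylation of the allylic alcohol; no stereocentre is touched.

Step 18
Reactants: 23 (S)-hex-5-en-2-yl (2E,4R,5S)-4-(tert-butyldimethylsilyloxy)-5-(triethylsilyloxy)hex-2-enoate; 13 but-3-enoic acid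
Product: 24 (3E,7S)-7-{[(2E,4R,5S)-4-(tert-butyldimethylsilyloxy)-5-(triethylsilyloxy)hex-2-enoyl]oxy}oct-3-enoic acid
Conditions: 13 (4 equiv), second-generation Hoveyda–Grubbs catalyst RuCl2(=CH-C6H4-2-O-i-Pr)(H2IMes) (5 mol %), CH2Cl2, 40 °C
Reagents that add atoms: none
Why: Olefin cross-metathesis of two unhindered terminal olefins with the cheap partner in excess; the conjugated (E)-enoate does not take part.

Step 19
Reactants: 24 (3E,7S)-7-{[(2E,4R,5S)-4-(tert-butyldimethylsilyloxy)-5-(triethylsilyloxy)hex-2-enoyl]oxy}oct-3-enoic acid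
Product: 25 allyl (3E,7S)-7-{[(2E,4R,5S)-4-(tert-butyldimethylsilyloxy)-5-(triethylsilyloxy)hex-2-enoyl]oxy}oct-3-enoate
Conditions: allyl bromide, KHCO3, DMF, rt
Reagents that add atoms: allyl bromide, C=CCBr
Why: SN2 O-alkylation of the carboxylate under weakly basic conditions that do not move the β,γ-olefin.

Step 20
Reactants: 25 allyl (3E,7S)-7-{[(2E,4R,5S)-4-(tert-butyldimethylsilyloxy)-5-(triethylsilyloxy)hex-2-enoyl]oxy}oct-3-enoate
Product: 26 allyl (7S)-3,4-epoxy-7-{[(2E,4R,5S)-4-(tert-butyldimethylsilyloxy)-5-(triethylsilyloxy)hex-2-enoyl]oxy}octanoate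
Conditions: mCPBA (1.2 equiv), NaHCO3, CH2Cl2, 0 °C
Reagents that add atoms: 3-chloroperbenzoic acid (mCPBA), OOC(=O)c1cccc(Cl)c1
Why: Prilezhaev epoxidation selects the 1,2-dialkyl olefin over the deactivated allyl ester olefin and the enoate.

Step 21
Reactants: 26 allyl (7S)-3,4-epoxy-7-{[(2E,4R,5S)-4-(tert-butyldimethylsilyloxy)-5-(triethylsilyloxy)hex-2-enoyl]oxy}octanoate
Product: 27 allyl (2E,7S)-4-hydroxy-7-{[(2E,4R,5S)-4-(tert-butyldimethylsilyloxy)-5-(triethylsilyloxy)hex-2-enoyl]oxy}oct-2-enoate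
Conditions: DBU (1.1 equiv), CH2Cl2, 0 °C
Reagents that add atoms: none
Why: E1cB opening of the β,γ-epoxy ester gives the (E)-γ-hydroxy enoate.

Step 22
Reactants: 27 allyl (2E,7S)-4-hydroxy-7-{[(2E,4R,5S)-4-(tert-butyldimethylsilyloxy)-5-(triethylsilyloxy)hex-2-enoyl]oxy}oct-2-enoate
Product: 28 allyl (2E,7S)-4-oxo-7-{[(2E,4R,5S)-4-(tert-butyldimethylsilyloxy)-5-(triethylsilyloxy)hex-2-enoyl]oxy}oct-2-enoate
Conditions: Dess–Martin periodinane (1.5 equiv), NaHCO3, CH2Cl2, 0 °C → rt
Reagents that add atoms: none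
Why: Dess–Martin oxidation of the allylic alcohol gives the acyclic (E)-4-oxo-2-enoate acceptor.

Step 23
Reactants: 18 (3Z,5R,6S,14S)-5-(tert-butyldimethylsilyloxy)-6,14-dimethyl-1,7-dioxacyclotetradec-3-ene-2,8,10,11-tetrone; 21 (3Z,5R,6S,9E,14S)-5-(tert-butyldimethylsilyloxy)-6,14-dimethyl-1,7-dioxacyclotetradeca-3,9-diene-2,8,11-trione
Product: 30 ring-A cyclopentanone bis-macrolide (1S,3S,4S,5S; C1–H), via open Michael adduct 29 (not isolated)
Conditions: 18 (1.1 equiv), quinine-derived 3,5-bis(trifluoromethyl)phenyl squaramide (10 mol %), toluene (0.1 M), −20 → 0 °C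
Reagents that add atoms: none
Why: Proposed new method: bifunctional tertiary-amine/squaramide-catalysed formal [3+2] Michael/aldol annulation of a 3,4-dioxo ester (C9 nucleophile and C11 carbonyl electrophile of 18) with a 4-oxo-2-enoate: the quinuclidine deprotonates the doubly activated C9–H of 18 while the squaramide hydrogen-bonds the ketone of 21, the enolate adds to the Re face of C9 of 21 (β to the ketone, the stronger acceptor) to set ring-A C5 (S) and give 29, whose ammonium-bound ketone enolate sits five atoms from the very electrophilic 1,2-dione carbonyl and closes by a reversible 5-exo aldol addition that places the C4 acyl group cis to the new C3 hydroxyl (hydrogen-bonded closed transition state) and trans to the C5 ester (thermodynamic), ring-A C1 being fixed because the 11-atom lactone bridge can only span C1/C3 cis; closest known reaction type: amine–thiourea or squaramide-catalysed Michael/aldol and Michael/Henry domino [3+2] annulations of cyclic 1,2-diones or α-keto esters with enals or nitroalkenes, which have not been shown for β,γ-diketo esters, for enedione acceptors or for joining two macrocycles.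

Step 24
Reactants: 30 ring-A cyclopentanone bis-macrolide (1S,3S,4S,5S; C1–H); 28 allyl (2E,7S)-4-oxo-7-{[(2E,4R,5S)-4-(tert-butyldimethylsilyloxy)-5-(triethylsilyloxy)hex-2-enoyl]oxy}oct-2-enoate
Product: 31 protected trimer allyl ester (ring A 1S,3S,4S,5S; side-chain CH(CO2allyl) R)
Conditions: 28 (1.5 equiv), quinidine-derived 3,5-bis(trifluoromethyl)phenyl squaramide (20 mol %), CH2Cl2 (1 M), rt, 72 h
Reagents that add atoms: none
Why: Organocatalytic Michael addition of a cyclic β-keto ester to a 4-oxo-2-enoate (attack β to the ketone): the C1 enolate of 30 can only be approached anti to the ring-B bridge, which sets C1 (S), and the hydrogen-bonded acceptor is attacked on the Si face of its C2, chosen by the catalyst, which sets the CH(CO2allyl) centre (R).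

Step 25
Reactants: 31 protected trimer allyl ester (ring A 1S,3S,4S,5S; side-chain CH(CO2allyl) R)
Product: 32 protected trimer carboxylic acid
Conditions: Pd(PPh3)4 (5 mol %), N-methylaniline (3 equiv), THF, rt
Reagents that add atoms: none
Why: Tsuji–Trost deallylation: the palladium catalyst ionises the allyl ester and N-methylaniline traps the π-allyl complex under neutral conditions that leave silyl ethers, enoates and the aldol untouched.

Step 26
Reactants: 32 protected trimer carboxylic acid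
Product: 33 target CNP0078817.1
Conditions: HF·pyridine, pyridine, THF, 0 °C → rt; NaH2PO4/Na2HPO4 buffer (pH 7) quench
Reagents that add atoms: none
Why: Fluoride-mediated global desilylation (three TBS ethers, one TES ether) under pyridine-buffered, weakly acidic conditions chosen so that the freed γ-hydroxy (Z)-enoates do not lactonise, the 5-O-acyl groups do not migrate and the aldol is not reversed; no stereocentre is touched.

## Compound list

1 | (S)-propylene oxide | C[C@H]1CO1 | starting material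
2 | allylmagnesium bromide | C=CC[Mg]Br | starting material
3 | (S)-hex-5-en-2-ol | C[C@H](O)CCC=C | intermediate
4 | propiolic acid | C#CC(=O)O | starting material
5 | (S)-hex-5-en-2-yl prop-2-ynoate | C#CC(=O)O[C@@H](C)CCC=C | intermediate
6 | ethyl (S)-lactate | CCOC(=O)[C@H](C)O | starting material
7 | ethyl (S)-2-(triethylsilyloxy)propanoate | CCOC(=O)[C@H](C)O[Si](CC)(CC)CC | intermediate
8 | (S)-2-(triethylsilyloxy)propanal | O=C[C@H](C)O[Si](CC)(CC)CC | intermediate
9 | methylzinc alkynylide of 5 (not isolated) | C[Zn]C#CC(=O)O[C@@H](C)CCC=C | intermediate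
10 | (S)-hex-5-en-2-yl (4R,5S)-4-hydroxy-5-(triethylsilyloxy)hex-2-ynoate | C[C@H](O[Si](CC)(CC)CC)[C@H](O)C#CC(=O)O[C@@H](C)CCC=C | intermediate
11 | (S)-hex-5-en-2-yl (4R,5S)-4-(tert-butyldimethylsilyloxy)-5-(triethylsilyloxy)hex-2-ynoate | C[C@H](O[Si](CC)(CC)CC)[C@H](O[Si](C)(C)C(C)(C)C)C#CC(=O)O[C@@H](C)CCC=C | intermediate
12 | (S)-hex-5-en-2-yl (4R,5S)-4-(tert-butyldimethylsilyloxy)-5-hydroxyhex-2-ynoate | C[C@H](O)[C@H](O[Si](C)(C)C(C)(C)C)C#CC(=O)O[C@@H](C)CCC=C | intermediate
13 | but-3-enoic acid | C=CCC(=O)O | starting material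
14 | (S)-hex-5-en-2-yl (4R,5S)-5-(but-3-enoyloxy)-4-(tert-butyldimethylsilyloxy)hex-2-ynoate | C=CCC(=O)O[C@@H](C)[C@H](O[Si](C)(C)C(C)(C)C)C#CC(=O)O[C@@H](C)CCC=C | intermediate
15 | (S)-hex-5-en-2-yl (2Z,4R,5S)-5-(but-3-enoyloxy)-4-(tert-butyldimethylsilyloxy)hex-2-enoate | C=CCC(=O)O[C@@H](C)[C@H](O[Si](C)(C)C(C)(C)C)/C=C\C(=O)O[C@@H](C)CCC=C | intermediate
16 | (3Z,5R,6S,10E,14S)-5-(tert-butyldimethylsilyloxy)-6,14-dimethyl-1,7-dioxacyclotetradeca-3,10-diene-2,8-dione (10E drawn, 10Z equally usable) | O=C1C/C=C/CC[C@H](C)OC(=O)/C=C\[C@@H](O[Si](C)(C)C(C)(C)C)[C@H](C)O1 | intermediate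
17 | (3Z,5R,6S,14S)-5-(tert-butyldimethylsilyloxy)-10,11-dihydroxy-6,14-dimethyl-1,7-dioxacyclotetradec-3-ene-2,8-dione (diol diastereomers) | O=C1CC(O)C(O)CC[C@H](C)OC(=O)/C=C\[C@@H](O[Si](C)(C)C(C)(C)C)[C@H](C)O1 | intermediate
18 | (3Z,5R,6S,14S)-5-(tert-butyldimethylsilyloxy)-6,14-dimethyl-1,7-dioxacyclotetradec-3-ene-2,8,10,11-tetrone (dione macrolide) | O=C1CC(=O)C(=O)CC[C@H](C)OC(=O)/C=C\[C@@H](O[Si](C)(C)C(C)(C)C)[C@H](C)O1 | intermediate
19 | (3Z,5R,6S,14S)-5-(tert-butyldimethylsilyloxy)-10,11-epoxy-6,14-dimethyl-1,7-dioxacyclotetradec-3-ene-2,8-dione (epoxide diastereomers) | O=C1CC2OC2CC[C@H](C)OC(=O)/C=C\[C@@H](O[Si](C)(C)C(C)(C)C)[C@H](C)O1 | intermediate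
20 | (3Z,5R,6S,9E,14S)-5-(tert-butyldimethylsilyloxy)-11-hydroxy-6,14-dimethyl-1,7-dioxacyclotetradeca-3,9-diene-2,8-dione (C11 epimers) | O=C1/C=C/C(O)CC[C@H](C)OC(=O)/C=C\[C@@H](O[Si](C)(C)C(C)(C)C)[C@H](C)O1 | intermediate
21 | (3Z,5R,6S,9E,14S)-5-(tert-butyldimethylsilyloxy)-6,14-dimethyl-1,7-dioxacyclotetradeca-3,9-diene-2,8,11-trione (enedione macrolide) | O=C1/C=C/C(=O)CC[C@H](C)OC(=O)/C=C\[C@@H](O[Si](C)(C)C(C)(C)C)[C@H](C)O1 | intermediate
22 | (S)-hex-5-en-2-yl (2E,4R,5S)-4-hydroxy-5-(triethylsilyloxy)hex-2-enoate | C[C@H](O[Si](CC)(CC)CC)[C@H](O)/C=C/C(=O)O[C@@H](C)CCC=C | intermediate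
23 | (S)-hex-5-en-2-yl (2E,4R,5S)-4-(tert-butyldimethylsilyloxy)-5-(triethylsilyloxy)hex-2-enoate | C[C@H](O[Si](CC)(CC)CC)[C@H](O[Si](C)(C)C(C)(C)C)/C=C/C(=O)O[C@@H](C)CCC=C | intermediate
24 | (3E,7S)-7-{[(2E,4R,5S)-4-(tert-butyldimethylsilyloxy)-5-(triethylsilyloxy)hex-2-enoyl]oxy}oct-3-enoic acid (3E drawn, E/Z mixture) | C[C@H](O[Si](CC)(CC)CC)[C@H](O[Si](C)(C)C(C)(C)C)/C=C/C(=O)O[C@@H](C)CC/C=C/CC(=O)O | intermediate
25 | allyl (3E,7S)-7-{[(2E,4R,5S)-4-(tert-butyldimethylsilyloxy)-5-(triethylsilyloxy)hex-2-enoyl]oxy}oct-3-enoate | C[C@H](O[Si](CC)(CC)CC)[C@H](O[Si](C)(C)C(C)(C)C)/C=C/C(=O)O[C@@H](C)CC/C=C/CC(=O)OCC=C | intermediate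
26 | allyl (7S)-3,4-epoxy-7-{[(2E,4R,5S)-4-(tert-butyldimethylsilyloxy)-5-(triethylsilyloxy)hex-2-enoyl]oxy}octanoate (epoxide diastereomers) | C[C@H](O[Si](CC)(CC)CC)[C@H](O[Si](C)(C)C(C)(C)C)/C=C/C(=O)O[C@@H](C)CCC1OC1CC(=O)OCC=C | intermediate
27 | allyl (2E,7S)-4-hydroxy-7-{[(2E,4R,5S)-4-(tert-butyldimethylsilyloxy)-5-(triethylsilyloxy)hex-2-enoyl]oxy}oct-2-enoate (C4 epimers) | C[C@H](O[Si](CC)(CC)CC)[C@H](O[Si](C)(C)C(C)(C)C)/C=C/C(=O)O[C@@H](C)CCC(O)/C=C/C(=O)OCC=C | intermediate
28 | allyl (2E,7S)-4-oxo-7-{[(2E,4R,5S)-4-(tert-butyldimethylsilyloxy)-5-(triethylsilyloxy)hex-2-enoyl]oxy}oct-2-enoate (acyclic enedione) | C[C@H](O[Si](CC)(CC)CC)[C@H](O[Si](C)(C)C(C)(C)C)/C=C/C(=O)O[C@@H](C)CCC(=O)/C=C/C(=O)OCC=C | intermediate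
29 | open Michael adduct (not isolated): C9 of tetrone 18 bonded to C9 of 21, that carbon now sp3 and (S), C10 of the former enedione a CH2; C9 of the tetrone ring epimerisable | O=C1C([C@@H]2CC(=O)CC[C@H](C)OC(=O)/C=C\[C@@H](O[Si](C)(C)C(C)(C)C)[C@H](C)OC2=O)C(=O)C(=O)CC[C@H](C)OC(=O)/C=C\[C@@H](O[Si](C)(C)C(C)(C)C)[C@H](C)O1 | intermediate
30 | ring-A cyclopentanone bis-macrolide: ring A (1S,3S,4S,5S) with C1–H, C2 ketone, C3–OH; ring B (from 18) bridges C1 (lactone C=O) and C3 (CH2CH2 chain); ring C (from 21) is fused at C4 (ketone) and C5 (lactone C=O); each macrolide keeps its (Z)-enoate, (R)-CH(OTBS) and two (S)-CH(CH3)O centres | [C@@H]12C(=O)O[C@@H](C)[C@H](O[Si](C)(C)C(C)(C)C)/C=C\C(=O)O[C@@H](C)CC[C@@](O)(C1=O)[C@H]1C(=O)CC[C@H](C)OC(=O)/C=C\[C@@H](O[Si](C)(C)C(C)(C)C)[C@H](C)OC(=O)[C@@H]12 | intermediate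
31 | protected trimer allyl ester: 30 carrying at C1 the (R)-CH(CO2allyl)CH2C(=O)CH2CH2CH(CH3)(S)-O-acyl side chain, acyl = (2E,4R,5S)-4-(TBSO)-5-(TESO)hex-2-enoyl | C[C@H](O[Si](CC)(CC)CC)[C@H](O[Si](C)(C)C(C)(C)C)/C=C/C(=O)O[C@@H](C)CCC(=O)C[C@@H](C(=O)OCC=C)[C@@]12C(=O)O[C@@H](C)[C@H](O[Si](C)(C)C(C)(C)C)/C=C\C(=O)O[C@@H](C)CC[C@@](O)(C1=O)[C@H]1C(=O)CC[C@H](C)OC(=O)/C=C\[C@@H](O[Si](C)(C)C(C)(C)C)[C@H](C)OC(=O)[C@@H]12 | intermediate
32 | protected trimer carboxylic acid (31 with free CO2H) | C[C@H](O[Si](CC)(CC)CC)[C@H](O[Si](C)(C)C(C)(C)C)/C=C/C(=O)O[C@@H](C)CCC(=O)C[C@@H](C(=O)O)[C@@]12C(=O)O[C@@H](C)[C@H](O[Si](C)(C)C(C)(C)C)/C=C\C(=O)O[C@@H](C)CC[C@@](O)(C1=O)[C@H]1C(=O)CC[C@H](C)OC(=O)/C=C\[C@@H](O[Si](C)(C)C(C)(C)C)[C@H](C)OC(=O)[C@@H]12 | intermediate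
33 | CNP0078817.1 | C[C@H](O)[C@H](O)/C=C/C(=O)O[C@@H](C)CCC(=O)C[C@@H](C(=O)O)[C@@]12C(=O)O[C@@H](C)[C@H](O)/C=C\C(=O)O[C@@H](C)CC[C@@](O)(C1=O)[C@H]1C(=O)CC[C@H](C)OC(=O)/C=C\[C@@H](O)[C@H](C)OC(=O)[C@@H]12 | target

## Step count and risks

Total step count: 26.
Longest linear sequence: 15 steps (1 → 2 → 5 → 6 → 7 → 8 → 9 → 10 → 13 → 14 → 15 → 23 → 24 → 25 → 26).

Steps most likely to fail:

Step 23, the new annulation, is the least certain. The catalyst may be mismatched with the two chiral macrocycles, 18 may self-condense, or the aldol may close with the wrong C3/C4 relationship. The fallback uses known chemistry only; it sets out from 18 and 21 and comes back at 30. The two C–C bonds are made in two separate classical operations under substrate control instead of one catalytic cascade. A tertiary-amine-catalysed Michael addition of the β-keto ester carbon of 18 to 21 (Et3N 10 mol %, THF, −20 °C, AcOH quench) is stopped at the open adduct 29, which is isolated; it is already a listed compound, so the new compounds here are none F0. 29 is then cyclised in a discrete base-mediated intramolecular aldol addition onto the 1,2-dione (catalytic DBU, CH2Cl2, −40 → 0 °C). The aldol is left to equilibrate by retro-aldol/aldol to the trans-C4/C5 isomer, and the diastereomers are separated by chromatography to give 30.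

Step 24 builds a quaternary carbon next to a tertiary one from a hindered, bridged donor in a bimolecular reaction. Retro-Michael reaction and poor control of the side-chain centre are the dangers. The fallback sets out from 18 and 28 and comes back at 31; it reverses the order of the two bond-forming events. The unhindered methylene of 18 is added first to 28 with the same squaramide class (known acyclic β-keto ester/4-oxo-2-enoate Michael chemistry, Si face of C2 of 28), so only a tertiary centre is made, giving the side-chain-bearing tetrone F1. F1 is then annulated with 21 as in step 23, so that the quaternary C1 arises inside the annulation and 31 is reached directly.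

Step 10, the 14-membered ring-closing metathesis, may suffer from chelation of the but-3-enoate carbene, olefin migration or oligomerisation. The fallback sets out from 11 (with 13) and comes back at 16; it closes the ring by macrolactonisation instead of metathesis.
- Cross-metathesis of the terminal olefin of 11 with but-3-enoic acid 13 (RuCl2(=CH-C6H4-2-O-i-Pr)(H2IMes), CH2Cl2, 40 °C) gives the bis-silyl ynoate acid F2.
- PPTS in MeOH removes the TES group to give the hydroxy acid F3; the linear ynoate prevents δ-lactonisation.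
- Shiina macrolactonisation (2-methyl-6-nitrobenzoic anhydride, DMAP, high dilution, CH2Cl2, rt) closes the O7–C8 ester to give the macrocyclic ynoate F4.
- Lindlar semi-hydrogenation of F4 (H2, Pd/CaCO3 poisoned with Pb(OAc)2, quinoline) gives 16.

The final desilylation (step 26) is the next most exposed step, because the freed γ-hydroxy (Z)-enoates can lactonise to butenolides; it is run cold and buffered for that reason.

## Further compounds

F0 | step 23 | none | none
F1 | step 24 | side-chain-bearing tetrone: 18 alkylated at C9 by C2 of 28, CH(CO2allyl) centre (R), C9 epimerisable | C[C@H](O[Si](CC)(CC)CC)[C@H](O[Si](C)(C)C(C)(C)C)/C=C/C(=O)O[C@@H](C)CCC(=O)C[C@@H](C(=O)OCC=C)C1C(=O)C(=O)CC[C@H](C)OC(=O)/C=C\[C@@H](O[Si](C)(C)C(C)(C)C)[C@H](C)OC1=O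
F2 | step 10 | (3E,7S)-7-{[(4R,5S)-4-(tert-butyldimethylsilyloxy)-5-(triethylsilyloxy)hex-2-ynoyl]oxy}oct-3-enoic acid | C[C@H](O[Si](CC)(CC)CC)[C@H](O[Si](C)(C)C(C)(C)C)C#CC(=O)O[C@@H](C)CC/C=C/CC(=O)O
F3 | step 10 | (3E,7S)-7-{[(4R,5S)-4-(tert-butyldimethylsilyloxy)-5-hydroxyhex-2-ynoyl]oxy}oct-3-enoic acid | C[C@H](O)[C@H](O[Si](C)(C)C(C)(C)C)C#CC(=O)O[C@@H](C)CC/C=C/CC(=O)O
F4 | step 10 | (5R,6S,10E,14S)-5-(tert-butyldimethylsilyloxy)-6,14-dimethyl-1,7-dioxacyclotetradec-10-en-3-yne-2,8-dione | O=C1C/C=C/CC[C@H](C)OC(=O)C#C[C@@H](O[Si](C)(C)C(C)(C)C)[C@H](C)O1
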